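**Retrosynthetic overview**
- The strategy rests on ring B, the 3,5-dihydroxyphenyl ring. Its hydroxyls at C3 and C5 are meta to each other and to C1, which carries the stilbene alkene; this is the alternating oxygen pattern of a tetraketide folded from the coumaroyl unit (ring A plus the alkene).
- Ring B is opened at the bond between C1 and its ortho carbon C2: an aldol closure of the C2 methylene onto the C7 cinnamoyl ketone of a linear methyl 3,5,7-trioxonon-8-enoate. The ester on that carbon is lost later as CO2.
- The trioxo ester comes from terminal C-acylation of the trianion of methyl 3,5-dioxohexanoate with an (E)-cinnamoyl Weinreb amide. The amide comes from a Heck reaction of silylated 2-geranyl-4-iodophenol with N-methoxy-N-methylacrylamide.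
- The geranyl C–C bond ortho to the phenol comes from C-alkylation of sodium 4-iodophenoxide with geranyl bromide.
- Ring order: ring A is bought as 4-iodophenol; ring B is the only ring formed (step 5). Hydrolysis, desilylation and decarboxylation finish the route.

Key step: step 5

Remark: the polycarbonyl compounds 10 and 11 are drawn as keto tautomers; they will exist largely as enol mixtures, which does not change the chemistry described.

**Step 1**
Reactants: 1 4-iodophenol; 2 geranyl bromide ((2E)-1-bromo-3,7-dimethylocta-2,6-diene)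
Product: 4 2-[(2E)-3,7-dimethylocta-2,6-dien-1-yl]-4-iodophenol, via sodium 4-iodophenoxide 3 (not isolated)
Conditions: NaH (1 equiv), toluene, 0 °C to rt; then 2 (slightly substoichiometric), rt
Reagents that add atoms: none
Why: Ortho C-alkylation of a phenoxide: in toluene the tightly ion-paired sodium phenoxide 3 should attack the primary allylic carbon of 2 through its ortho carbon (SN2, so the E alkene is carried over), the para position being blocked by iodine and the neutral O-geranyl ether by-product being removable by base extraction.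

**Step 2**
Reactants: 4 2-[(2E)-3,7-dimethylocta-2,6-dien-1-yl]-4-iodophenol
Product: 5 tert-butyl{2-[(2E)-3,7-dimethylocta-2,6-dien-1-yl]-4-iodophenoxy}dimethylsilane
Conditions: TBSCl, imidazole, DMF, rt
Reagents that add atoms: tert-butyldimethylsilyl chloride (TBSCl), CC(C)(C)[Si](C)(C)Cl
Why: Imidazole-promoted silylation masks the phenol, which would otherwise quench the trianion of step 4 and, as a para-phenoxide, deactivate the amide carbonyl; the ortho geranyl group shields the silyl ether in the later basic steps.

**Step 3**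
Reactants: 5 tert-butyl{2-[(2E)-3,7-dimethylocta-2,6-dien-1-yl]-4-iodophenoxy}dimethylsilane; 6 N-methoxy-N-methylacrylamide
Product: 7 (2E)-3-{4-[(tert-butyldimethylsilyl)oxy]-3-[(2E)-3,7-dimethylocta-2,6-dien-1-yl]phenyl}-N-methoxy-N-methylprop-2-enamide
Conditions: Pd(OAc)2 (cat.), P(o-tol)3 (cat.), Et3N, MeCN, 80 °C
Reagents that add atoms: none
Why: Mizoroki–Heck reaction: oxidative addition of the aryl iodide to zerovalent palladium, insertion of the electron-poor terminal acrylamide and syn β-hydride elimination should give the E alkene, while the hindered trisubstituted geranyl alkenes do not insert.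

**Step 4**
Reactants: 7 (2E)-3-{4-[(tert-butyldimethylsilyl)oxy]-3-[(2E)-3,7-dimethylocta-2,6-dien-1-yl]phenyl}-N-methoxy-N-methylprop-2-enamide; 8 methyl 3,5-dioxohexanoate
Product: 10 methyl (8E)-9-{4-[(tert-butyldimethylsilyl)oxy]-3-[(2E)-3,7-dimethylocta-2,6-dien-1-yl]phenyl}-3,5,7-trioxonon-8-enoate, via trilithium trianion 9 (not isolated)
Conditions: 8 (1.5 equiv), LiN(i-Pr)2 (LDA, 3 equiv per 8), THF, 0 °C; then 7, −78 to −20 °C; AcOH, −78 °C; crude 10 used at once
Reagents that add atoms: none
Why: Terminal C-acylation of a β-polycarbonyl polyanion: the last-formed and most basic C6 carbanion of trianion 9 should add 1,2 to the Weinreb amide, whose chelated tetrahedral adduct holds until the cold acetic acid quench and so prevents over-addition and cyclization of the sensitive triketo ester in the pot.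

**Step 5**
Reactants: 10 methyl (8E)-9-{4-[(tert-butyldimethylsilyl)oxy]-3-[(2E)-3,7-dimethylocta-2,6-dien-1-yl]phenyl}-3,5,7-trioxonon-8-enoate
Product: 12 methyl 2-[(E)-2-{4-[(tert-butyldimethylsilyl)oxy]-3-[(2E)-3,7-dimethylocta-2,6-dien-1-yl]phenyl}ethenyl]-4,6-dihydroxybenzoate, via cyclic aldol adduct 11 (not isolated)
Conditions: Et3N (2 equiv), CH2Cl2, 0 °C to rt
Reagents that add atoms: none
Why: Triethylamine equilibrates the enolates of 10; the C4 and C6 methylenes between two ketones are the most acidic, but the C4 enolate can only close four-membered rings and the C6 enolate only the Claisen ring onto the poorly electrophilic methyl ester, so the less populated C2 enolate is the one with a good partner, the C7 ketone (Curtin–Hammett control). The C2–C7 bond forms by a 6-(enolendo)-exo-trig intramolecular aldol addition to give β-hydroxy ketone 11, which loses water by E1cB across C6–C7 and enolizes twice to the arene 12, closing ring B without any oxidant, so the geranyl alkenes and the E alkene are untouched. The closest known reaction type is the weak-base aldol aromatization of 3,5,7-triketo esters and of diketo-dioxinones to β-resorcylates, cinnamoyl-terminated chains included. No stereocenter is set: the two centres of 11 form without control and are erased on aromatization. The selectivity needed is aldol (C2 to C7) over Claisen closure (C6 to C1), 2-pyrone lactonization, 4-pyranone formation and conjugate addition at C9. It should be secured by the weak amine base in an aprotic solvent (no alkoxide to drive acyl substitution, no acid to drive pyranone formation), by the ketone being a better electrophile than the methyl ester, and by the para-silyloxy group, which lowers the Michael reactivity of C9.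

**Step 6**
Reactants: 12 methyl 2-[(E)-2-{4-[(tert-butyldimethylsilyl)oxy]-3-[(2E)-3,7-dimethylocta-2,6-dien-1-yl]phenyl}ethenyl]-4,6-dihydroxybenzoate
Product: 14 schweinfurthin I, via resorcylic acid 13 (not isolated)
Conditions: KOH (excess), MeOH/H2O (degassed), reflux, argon, dark; then AcOH to pH 6–7, 60 °C
Reagents that add atoms: none
Why: Hydroxide should cleave the aryl silyl ether and saponify the hindered salicylate-type ester (acyl–oxygen cleavage), and the resulting 2,4-dihydroxybenzoate 13 should lose CO2 by ipso protonation in the hot non-acidic medium (β-resorcylic acid decarboxylation, as with orsellinate and cannabigerolate esters), while keeping the pH at or above 6 avoids acid-promoted lactonization of the stilbene acid and chroman formation from the ortho-geranylphenol.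

**Compound list**
1 | 4-iodophenol | Oc1ccc(I)cc1 | starting material
2 | geranyl bromide, (2E)-1-bromo-3,7-dimethylocta-2,6-diene | CC(C)=CCC/C(C)=C/CBr | starting material
3 | sodium 4-iodophenoxide | [Na+].[O-]c1ccc(I)cc1 | intermediate (not isolated)
4 | 2-[(2E)-3,7-dimethylocta-2,6-dien-1-yl]-4-iodophenol | CC(C)=CCC/C(C)=C/Cc1cc(I)ccc1O | intermediate
5 | tert-butyl{2-[(2E)-3,7-dimethylocta-2,6-dien-1-yl]-4-iodophenoxy}dimethylsilane | CC(C)=CCC/C(C)=C/Cc1cc(I)ccc1O[Si](C)(C)C(C)(C)C | intermediate
6 | N-methoxy-N-methylacrylamide | C=CC(=O)N(C)OC | starting material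
7 | (2E)-3-{4-[(tert-butyldimethylsilyl)oxy]-3-[(2E)-3,7-dimethylocta-2,6-dien-1-yl]phenyl}-N-methoxy-N-methylprop-2-enamide | CON(C)C(=O)/C=C/c1ccc(O[Si](C)(C)C(C)(C)C)c(C/C=C(\C)CCC=C(C)C)c1 | intermediate
8 | methyl 3,5-dioxohexanoate | COC(=O)CC(=O)CC(C)=O | starting material
9 | trilithium trianion of methyl 3,5-dioxohexanoate | [Li+].[Li+].[Li+].COC(=O)[CH-]C(=O)[CH-]C(=O)[CH2-] | intermediate (not isolated)
10 | methyl (8E)-9-{4-[(tert-butyldimethylsilyl)oxy]-3-[(2E)-3,7-dimethylocta-2,6-dien-1-yl]phenyl}-3,5,7-trioxonon-8-enoate | COC(=O)CC(=O)CC(=O)CC(=O)/C=C/c1ccc(O[Si](C)(C)C(C)(C)C)c(C/C=C(\C)CCC=C(C)C)c1 | intermediate (key-step precursor)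
11 | methyl 2-[(E)-2-{4-[(tert-butyldimethylsilyl)oxy]-3-[(2E)-3,7-dimethylocta-2,6-dien-1-yl]phenyl}ethenyl]-2-hydroxy-4,6-dioxocyclohexane-1-carboxylate (mixture of diastereomers) | COC(=O)C1C(=O)CC(=O)CC1(O)/C=C/c1ccc(O[Si](C)(C)C(C)(C)C)c(C/C=C(\C)CCC=C(C)C)c1 | intermediate (not isolated)
12 | methyl 2-[(E)-2-{4-[(tert-butyldimethylsilyl)oxy]-3-[(2E)-3,7-dimethylocta-2,6-dien-1-yl]phenyl}ethenyl]-4,6-dihydroxybenzoate | COC(=O)c1c(O)cc(O)cc1/C=C/c1ccc(O[Si](C)(C)C(C)(C)C)c(C/C=C(\C)CCC=C(C)C)c1 | intermediate (key-step product)
13 | 2-[(E)-2-{3-[(2E)-3,7-dimethylocta-2,6-dien-1-yl]-4-hydroxyphenyl}ethenyl]-4,6-dihydroxybenzoic acid (present in the flask as its potassium salt) | OC(=O)c1c(O)cc(O)cc1/C=C/c1ccc(O)c(C/C=C(\C)CCC=C(C)C)c1 | intermediate (not isolated)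
14 | schweinfurthin I, 5-[(E)-2-{3-[(2E)-3,7-dimethylocta-2,6-dien-1-yl]-4-hydroxyphenyl}ethenyl]benzene-1,3-diol | CC(C)=CCC/C(C)=C/Cc1cc(/C=C/c2cc(O)cc(O)c2)ccc1O | target

**Step count**
Total steps: 6. Longest linear sequence: 6 steps, from 4-iodophenol 1.

**Steps most likely to fail**

Step 5 (key aldol aromatization). Enolate equilibration may channel the chain into Claisen closure from C6 onto the ester, lactonization to a 2-pyrone, or conjugate addition at C9, faster than the C2-to-C7 aldol closure and dehydration. The fallback masks the carboxyl end as a dioxinone, which cannot act as an acyl acceptor at room temperature, and sets out from amide 7. Commercial 2,2,6-trimethyl-4H-1,3-dioxin-4-one would be deprotonated with LiN(SiMe3)2 in THF at −78 °C and C-acetylated with acetyl chloride to give 2,2-dimethyl-6-(2-oxopropyl)-4H-1,3-dioxin-4-one F1. After double deprotonation with LiN(i-Pr)2, F1 would be acylated at its terminal methyl with 7 to give 6-[(5E)-6-aryl-2,4-dioxohex-5-en-1-yl]-2,2-dimethyl-4H-1,3-dioxin-4-one F2. Triethylamine in CH2Cl2 should then close and aromatize ring B by the same aldol–dehydration sequence to give the acetonide-protected resorcylate, 5-[(E)-2-arylethenyl]-7-hydroxy-2,2-dimethyl-4H-1,3-benzodioxin-4-one F3. KOH in aqueous methanol, as in step 6, would open the acetonide ester and remove the silyl group; this comes back to the route at 13, which goes on to 14 in the same flask.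

Step 4 (trianion acylation). The polyanion may add in conjugate fashion to the cinnamoyl acceptor or act only as a base, and the sensitive triketo ester may cyclize without control during work-up. The fallback replaces acylation by aldol addition and oxidation and sets out from 7. Reduction with i-Bu2AlH in THF at −78 °C should give (2E)-3-{4-[(tert-butyldimethylsilyl)oxy]-3-[(2E)-3,7-dimethylocta-2,6-dien-1-yl]phenyl}prop-2-enal F4. Trianion 9 should add 1,2 to this aldehyde through its terminal carbon to give the stable methyl (8E)-9-aryl-7-hydroxy-3,5-dioxonon-8-enoate F5 (racemic at C7). Activated MnO2 in CH2Cl2 should oxidize the allylic alcohol under neutral conditions, which comes back to the route at 10.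

Step 1 (ortho C-geranylation). The ambident phenoxide may react at oxygen, alkylate twice, or attack the allylic bromide with transposition, so that little of the ortho mono-C-alkylated phenol forms. The fallback makes the aryl–geranyl bond from an aryl-metal reagent and sets out from geranyl bromide 2 and commercial 4-bromo-2-iodophenol. Silylation (TBSCl, imidazole, DMF) would give (4-bromo-2-iodophenoxy)(tert-butyl)dimethylsilane F6. Selective iodine–magnesium exchange (i-PrMgCl·LiCl, THF, −20 °C), transmetalation with CuBr·SMe2 and alkylation with 2 at the primary allylic carbon should give {4-bromo-2-[(2E)-3,7-dimethylocta-2,6-dien-1-yl]phenoxy}(tert-butyl)dimethylsilane F7. A Heck reaction of this aryl bromide with 6 (Pd(OAc)2, P(o-tol)3, Et3N, DMF, 100 °C) comes back to the route at 7.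

**Further compounds**
F1 | step 5 | 2,2-dimethyl-6-(2-oxopropyl)-4H-1,3-dioxin-4-one | CC(=O)CC1=CC(=O)OC(C)(C)O1
F2 | step 5 | 6-[(5E)-6-{4-[(tert-butyldimethylsilyl)oxy]-3-[(2E)-3,7-dimethylocta-2,6-dien-1-yl]phenyl}-2,4-dioxohex-5-en-1-yl]-2,2-dimethyl-4H-1,3-dioxin-4-one | CC1(C)OC(=O)C=C(CC(=O)CC(=O)/C=C/c2ccc(O[Si](C)(C)C(C)(C)C)c(C/C=C(\C)CCC=C(C)C)c2)O1
F3 | step 5 | 5-[(E)-2-{4-[(tert-butyldimethylsilyl)oxy]-3-[(2E)-3,7-dimethylocta-2,6-dien-1-yl]phenyl}ethenyl]-7-hydroxy-2,2-dimethyl-4H-1,3-benzodioxin-4-one | CC1(C)OC(=O)c2c(/C=C/c3ccc(O[Si](C)(C)C(C)(C)C)c(C/C=C(\C)CCC=C(C)C)c3)cc(O)cc2O1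
F4 | step 4 | (2E)-3-{4-[(tert-butyldimethylsilyl)oxy]-3-[(2E)-3,7-dimethylocta-2,6-dien-1-yl]phenyl}prop-2-enal | O=C/C=C/c1ccc(O[Si](C)(C)C(C)(C)C)c(C/C=C(\C)CCC=C(C)C)c1
F5 | step 4 | methyl (8E)-9-{4-[(tert-butyldimethylsilyl)oxy]-3-[(2E)-3,7-dimethylocta-2,6-dien-1-yl]phenyl}-7-hydroxy-3,5-dioxonon-8-enoate (racemic at C7) | COC(=O)CC(=O)CC(=O)CC(O)/C=C/c1ccc(O[Si](C)(C)C(C)(C)C)c(C/C=C(\C)CCC=C(C)C)c1
F6 | step 1 | (4-bromo-2-iodophenoxy)(tert-butyl)dimethylsilane | CC(C)(C)[Si](C)(C)Oc1ccc(Br)cc1I
F7 | step 1 | {4-bromo-2-[(2E)-3,7-dimethylocta-2,6-dien-1-yl]phenoxy}(tert-butyl)dimethylsilane | CC(C)=CCC/C(C)=C/Cc1cc(Br)ccc1O[Si](C)(C)C(C)(C)C
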